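**Retrosynthetic overview**
1. Target 15 ⇐ acetate methanolysis and chelation-controlled ortho-O-demethylation of the diacetyl dimethoxy benzophenone 12.
2. 12 ⇐ Friedel–Crafts acylation at C5 of the 2,4-dimethoxyphenyl ring of diarylpropane acetate 9 with 4-acetoxybenzoyl chloride 11.
3. 9 ⇐ 1,3-diarylpropane phenol 8 ⇐ full reduction (C=C, O-benzyl, C=O → CH2) of chalcone 4.
4. Chalcone 4 ⇐ Claisen–Schmidt aldol condensation of 2,4-dimethoxybenzaldehyde 1 with 4'-benzyloxyacetophenone 2; this C–C bond joins the two fragments and creates the three-carbon tether.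
5. No ring is formed: all three benzene rings come from the starting materials.

Assumption: the target has no stereocentre and no stereogenic double bond (it is achiral), so no enantiocontrol is needed.

**Route**

Step 1
Reactants: 1 2,4-dimethoxybenzaldehyde; 2 1-[4-(benzyloxy)phenyl]ethan-1-one
Product: 4 (E)-1-[4-(benzyloxy)phenyl]-3-(2,4-dimethoxyphenyl)prop-2-en-1-one, via β-hydroxy ketone 3 (not isolated)
Conditions: KOH (50% aq.), EtOH, 0 °C → rt, 16–24 h; filter the precipitated chalcone
Reagents that add atoms: none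
Why: Claisen–Schmidt aldol condensation of the ketone enolate with a non-enolisable aldehyde, followed by E1cB dehydration to the conjugated (E)-enone, which crystallises and drives the equilibrium.

Step 2
Reactants: 4 (E)-1-[4-(benzyloxy)phenyl]-3-(2,4-dimethoxyphenyl)prop-2-en-1-one
Product: 6 3-(2,4-dimethoxyphenyl)-1-(4-hydroxyphenyl)propan-1-one, via saturated benzyl ether 5 (not isolated)
Conditions: H2 (1 atm), 10% Pd/C, EtOAc–MeOH 1:1, rt
Reagents that add atoms: none
Why: Catalytic hydrogenation saturates the enone C=C and hydrogenolyses the benzyl ether, while the electron-rich 4-hydroxyphenyl ketone is reduced only slowly under neutral conditions (any over-reduced material converges in step 3).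

Step 3
Reactants: 6 3-(2,4-dimethoxyphenyl)-1-(4-hydroxyphenyl)propan-1-one
Product: 8 4-[3-(2,4-dimethoxyphenyl)propyl]phenol, via benzylic alcohol 7 (not isolated)
Conditions: Et3SiH (3 equiv), TFA, 0 °C → rt
Reagents that add atoms: none
Why: Ionic hydrogenation (Et3SiH/TFA deoxygenation), in which the protonated p-hydroxyaryl ketone and then the p-hydroxybenzylic cation are each trapped by silane hydride to give the methylene.

Step 4
Reactants: 8 4-[3-(2,4-dimethoxyphenyl)propyl]phenol
Product: 9 4-[3-(2,4-dimethoxyphenyl)propyl]phenyl acetate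
Conditions: Ac2O, pyridine, cat. DMAP, CH2Cl2, rt
Reagents that add atoms: acetic anhydride, CC(=O)OC(C)=O
Why: DMAP-catalysed O-acetylation gives a Lewis-acid-stable phenol protecting group that also deactivates this ring towards the coming Friedel–Crafts acylation.

Step 5
Reactants: 10 4-acetoxybenzoic acid
Product: 11 4-acetoxybenzoyl chloride
Conditions: (COCl)2, cat. DMF, CH2Cl2, 0 °C → rt; evaporate, use crude
Reagents that add atoms: oxalyl chloride, O=C(Cl)C(=O)Cl
Why: DMF-catalysed (Vilsmeier-type) conversion of a carboxylic acid into its acid chloride with only gaseous by-products, under which the aryl acetate is inert.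

Step 6
Reactants: 9 4-[3-(2,4-dimethoxyphenyl)propyl]phenyl acetate; 11 4-acetoxybenzoyl chloride
Product: 12 4-{3-[5-(4-acetoxybenzoyl)-2,4-dimethoxyphenyl]propyl}phenyl acetate
Conditions: AlCl3 (3 equiv, premixed with 11), CH2Cl2, 0 °C, 1–2 h; ice/1 M HCl quench
Reagents that add atoms: none
Why: Friedel–Crafts acylation goes to the far more nucleophilic dimethoxy ring at C5 (para to one OMe, ortho to the other, the only unhindered doubly activated site), the acetoxyphenyl ring being deactivated; any ortho-demethylated material formed here is simply 14.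

Step 7
Reactants: 12 4-{3-[5-(4-acetoxybenzoyl)-2,4-dimethoxyphenyl]propyl}phenyl acetate
Product: 14 4-{3-[5-(4-acetoxybenzoyl)-4-hydroxy-2-methoxyphenyl]propyl}phenyl acetate, via aryloxydichloroborane chelate 13 (not isolated)
Conditions: BCl3 (1 M in CH2Cl2, 3 equiv), CH2Cl2, −78 → 0 °C; H2O/aq. NaHCO3 work-up
Reagents that add atoms: boron trichloride, ClB(Cl)Cl (its B and Cl stay only in intermediate 13 and are lost on hydrolysis; 14 gains no heavy atom)
Why: Chelation-controlled Lewis-acid ether cleavage, in which BCl3 bound to the ketone oxygen cleaves only the methyl ether ortho to the carbonyl through a six-membered chelate and leaves the para OMe and the aryl acetates untouched at low temperature.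

Step 8
Reactants: 14 4-{3-[5-(4-acetoxybenzoyl)-4-hydroxy-2-methoxyphenyl]propyl}phenyl acetate
Product: 15 {2-hydroxy-5-[3-(4-hydroxyphenyl)propyl]-4-methoxyphenyl}(4-hydroxyphenyl)methanone
Conditions: conc. HCl (cat.), MeOH, 50 °C
Reagents that add atoms: none
Why: Acid-catalysed transesterification (methanolysis) of the two activated aryl acetates releases both phenols without affecting the aryl methyl ether or the benzophenone.

**Compound list**
1 | 2,4-dimethoxybenzaldehyde | COc1ccc(C=O)c(OC)c1 | starting material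
2 | 1-[4-(benzyloxy)phenyl]ethan-1-one (4'-benzyloxyacetophenone) | CC(=O)c1ccc(OCc2ccccc2)cc1 | starting material
3 | 1-[4-(benzyloxy)phenyl]-3-(2,4-dimethoxyphenyl)-3-hydroxypropan-1-one (racemic aldol adduct) | COc1ccc(C(O)CC(=O)c2ccc(OCc3ccccc3)cc2)c(OC)c1 | intermediate (not isolated)
4 | (E)-1-[4-(benzyloxy)phenyl]-3-(2,4-dimethoxyphenyl)prop-2-en-1-one | COc1ccc(/C=C/C(=O)c2ccc(OCc3ccccc3)cc2)c(OC)c1 | intermediate
5 | 1-[4-(benzyloxy)phenyl]-3-(2,4-dimethoxyphenyl)propan-1-one | COc1ccc(CCC(=O)c2ccc(OCc3ccccc3)cc2)c(OC)c1 | intermediate (not isolated)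
6 | 3-(2,4-dimethoxyphenyl)-1-(4-hydroxyphenyl)propan-1-one | COc1ccc(CCC(=O)c2ccc(O)cc2)c(OC)c1 | intermediate
7 | 4-[3-(2,4-dimethoxyphenyl)-1-hydroxypropyl]phenol (racemic) | COc1ccc(CCC(O)c2ccc(O)cc2)c(OC)c1 | intermediate (not isolated)
8 | 4-[3-(2,4-dimethoxyphenyl)propyl]phenol | COc1ccc(CCCc2ccc(O)cc2)c(OC)c1 | intermediate
9 | 4-[3-(2,4-dimethoxyphenyl)propyl]phenyl acetate | COc1ccc(CCCc2ccc(OC(C)=O)cc2)c(OC)c1 | intermediate
10 | 4-acetoxybenzoic acid | CC(=O)Oc1ccc(C(=O)O)cc1 | starting material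
11 | 4-acetoxybenzoyl chloride | CC(=O)Oc1ccc(C(Cl)=O)cc1 | intermediate
12 | 4-{3-[5-(4-acetoxybenzoyl)-2,4-dimethoxyphenyl]propyl}phenyl acetate | COc1cc(OC)c(C(=O)c2ccc(OC(C)=O)cc2)cc1CCCc1ccc(OC(C)=O)cc1 | intermediate
13 | 4-{3-[5-(4-acetoxybenzoyl)-4-(dichloroboranyloxy)-2-methoxyphenyl]propyl}phenyl acetate | COc1cc(OB(Cl)Cl)c(C(=O)c2ccc(OC(C)=O)cc2)cc1CCCc1ccc(OC(C)=O)cc1 | intermediate (not isolated)
14 | 4-{3-[5-(4-acetoxybenzoyl)-4-hydroxy-2-methoxyphenyl]propyl}phenyl acetate | COc1cc(O)c(C(=O)c2ccc(OC(C)=O)cc2)cc1CCCc1ccc(OC(C)=O)cc1 | intermediate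
15 | {2-hydroxy-5-[3-(4-hydroxyphenyl)propyl]-4-methoxyphenyl}(4-hydroxyphenyl)methanone (achiral) | COc1cc(O)c(C(=O)c2ccc(O)cc2)cc1CCCc1ccc(O)cc1 | target

**Step count**
Total steps: 8. Longest linear sequence: 7 (steps 1, 2, 3, 4, 6, 7, 8); step 5 is a one-step side branch.

**Steps most likely to fail** (most risky first: 6, then 3, then 7)

Step 6 (Friedel–Crafts acylation: Lewis-acid ether or acetate cleavage, incomplete regiocontrol). The fallback sets out from 8 and comes back at 12, replacing electrophilic acylation by an aryllithium addition. Phenol 8 is silylated (TBSCl, imidazole, DMF) to tert-butyl{4-[3-(2,4-dimethoxyphenyl)propyl]phenoxy}dimethylsilane F2. NBS (MeCN, 0 °C) brominates the dimethoxy ring at C5 to give {4-[3-(5-bromo-2,4-dimethoxyphenyl)propyl]phenoxy}(tert-butyl)dimethylsilane F3. Bromine–lithium exchange (n-BuLi, THF, −78 °C) gives the 5-lithio-2,4-dimethoxyaryl species F4, which adds to commercial 4-(tert-butyldimethylsilyloxy)benzaldehyde to give the bis-silylated diarylmethanol F5. MnO2 (CH2Cl2, rt) oxidises this to the bis-silylated 2,4-dimethoxybenzophenone F6. TBAF (THF, 0 °C) removes both silyl groups to give {2,4-dimethoxy-5-[3-(4-hydroxyphenyl)propyl]phenyl}(4-hydroxyphenyl)methanone F7, and Ac2O/pyridine converts this into 12.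

Step 3 (ionic hydrogenation: the p-hydroxybenzylic cation may alkylate the electron-rich dimethoxy ring of a second molecule). The fallback sets out from 6 and comes back at 8, and avoids any benzylic cation. Ketone 6 is treated with ethane-1,2-dithiol and BF3·OEt2 (CH2Cl2, rt) to give the dithiolane 4-{2-[2-(2,4-dimethoxyphenyl)ethyl]-1,3-dithiolan-2-yl}phenol F1, which Raney nickel (EtOH, reflux) desulfurises to 8 (Mozingo reduction).

Step 7 (selective mono-demethylation: over-cleavage of the second OMe or loss of acetate). The fallback sets out from 12 and comes back at 14, replacing selective demethylation by exhaustive demethylation and selective re-methylation. Both methyl ethers of 12 are cleaved with BBr3 (CH2Cl2, −78 → 0 °C, aqueous work-up) to give 4-{3-[5-(4-acetoxybenzoyl)-2,4-dihydroxyphenyl]propyl}phenyl acetate F8. TMSCHN2 (MeOH–toluene, rt) then methylates only the free 4-OH para to the ketone, because the 2-OH is locked in the hydrogen bond to the carbonyl, and this gives 14.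

**Further compounds**
F1 | step 3 | 4-{2-[2-(2,4-dimethoxyphenyl)ethyl]-1,3-dithiolan-2-yl}phenol | COc1ccc(CCC2(c3ccc(O)cc3)SCCS2)c(OC)c1
F2 | step 6 | tert-butyl{4-[3-(2,4-dimethoxyphenyl)propyl]phenoxy}dimethylsilane | COc1ccc(CCCc2ccc(O[Si](C)(C)C(C)(C)C)cc2)c(OC)c1
F3 | step 6 | {4-[3-(5-bromo-2,4-dimethoxyphenyl)propyl]phenoxy}(tert-butyl)dimethylsilane | COc1cc(OC)c(Br)cc1CCCc1ccc(O[Si](C)(C)C(C)(C)C)cc1
F4 | step 6 | (5-{3-[4-(tert-butyldimethylsilyloxy)phenyl]propyl}-2,4-dimethoxyphenyl)lithium | COc1cc(OC)c([Li])cc1CCCc1ccc(O[Si](C)(C)C(C)(C)C)cc1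
F5 | step 6 | [4-(tert-butyldimethylsilyloxy)phenyl](5-{3-[4-(tert-butyldimethylsilyloxy)phenyl]propyl}-2,4-dimethoxyphenyl)methanol (racemic) | COc1cc(OC)c(C(O)c2ccc(O[Si](C)(C)C(C)(C)C)cc2)cc1CCCc1ccc(O[Si](C)(C)C(C)(C)C)cc1
F6 | step 6 | [4-(tert-butyldimethylsilyloxy)phenyl](5-{3-[4-(tert-butyldimethylsilyloxy)phenyl]propyl}-2,4-dimethoxyphenyl)methanone | COc1cc(OC)c(C(=O)c2ccc(O[Si](C)(C)C(C)(C)C)cc2)cc1CCCc1ccc(O[Si](C)(C)C(C)(C)C)cc1
F7 | step 6 | {2,4-dimethoxy-5-[3-(4-hydroxyphenyl)propyl]phenyl}(4-hydroxyphenyl)methanone | COc1cc(OC)c(C(=O)c2ccc(O)cc2)cc1CCCc1ccc(O)cc1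
F8 | step 7 | 4-{3-[5-(4-acetoxybenzoyl)-2,4-dihydroxyphenyl]propyl}phenyl acetate | CC(=O)Oc1ccc(CCCc2cc(C(=O)c3ccc(OC(C)=O)cc3)c(O)cc2O)cc1
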